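**Plan**

- Retrosynthetic cuts, in this order: the lactone O–C6 bond (back to a C5-keto acid on the intact ten-membered ring); C4–C5 (ring opened to a vinyl iodide and an aldehyde); the C8 ester; C7–C8 (aldehyde plus 2-(alkoxycarbonyl)allylboronate); C2–C3 (Weinreb amide plus acetylide).
- Forward: the C8–C10/C1–C2 chain comes from (R)-mevalonolactone; C3/C4/C15 are added as an alkyne and turned into the (Z)-iodoalkene; the allylboration joins C5–C7 and C11–C13; after esterification a Nozaki–Hiyama–Kishi reaction closes the carbocycle at C4–C5; the γ-lactone is the last ring.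
- Stereochemistry: C10 is bought; C2 by Noyori transfer hydrogenation; C7/C8 by a chiral-acid-catalysed chair-type allylboration; C6 in the key step under control of C7; C5 by Felkin reduction next to the new C6–O bond; the 3Z alkene by trans-hydroalumination/iodination; the side-chain Z geometry from (Z)-2-iodocrotyl alcohol.
- Enabling feature: C6 is the only enolisable carbon next to a C5 carbonyl (C4 is an sp2 ring carbon) and lies 1,4 to the carboxyl carbon C12 (C12–C11–C7–C6). The C5 oxygen of the target is therefore carried as a ketone, and its iodine(III)-umpoled enol is trapped 5-exo by the acrylic acid.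

Key step: step 22

Assumption: germacranolide numbering is used throughout, also for open-chain ("4,5-seco") intermediates (C1–C10 ring, C11–C13 lactone carbons, C14 methyl, C15 CH2O); compounds 1, 5, 11, 12 and 17 are taken as purchasable.

**Route**

Step 1
Reactants: 1 (R)-mevalonolactone
Product: 2 Weinreb amide diol
Conditions: MeNH(OMe)·HCl, i-PrMgCl, THF, −20 → 0 °C
Reagents that add atoms: N,O-dimethylhydroxylamine hydrochloride, CNOC.Cl
Why: Weinreb aminolysis of the δ-lactone by the magnesium amide should open the ring without touching the bought C10 stereocentre.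

Step 2
Reactants: 2 Weinreb amide diol
Product: 4 TES/TBS-protected Weinreb amide, via mono-TES ether 3 (not isolated)
Conditions: TESCl, imidazole, CH2Cl2, −20 °C; then TBSOTf, 2,6-lutidine, 0 °C → rt
Reagents that add atoms: chlorotriethylsilane, CC[Si](Cl)(CC)CC; tert-butyldimethylsilyl triflate, CC(C)(C)[Si](C)(C)OS(=O)(=O)C(F)(F)F
Why: Sequential silylation should take the primary alcohol first with the silyl chloride and then the tertiary alcohol with the more reactive silyl triflate.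

Step 3
Reactants: 4 TES/TBS-protected Weinreb amide; 5 propargyl TBDPS ether
Product: 6 ynone
Conditions: 5, n-BuLi, THF, −78 °C; then 4, −78 → −20 °C; aq. NH4Cl
Reagents that add atoms: none
Why: Weinreb ketone synthesis with a lithium acetylide forms C2–C3, the chelated tetrahedral adduct preventing over-addition.

Step 4
Reactants: 6 ynone
Product: 7 (R)-propargylic alcohol
Conditions: RuCl[(R,R)-TsDPEN](p-cymene) (cat.), i-PrOH, rt
Reagents that add atoms: none
Why: Noyori asymmetric transfer hydrogenation of an ynone should set C2 (R) under catalyst control, the alkyne acting as the π-substituent.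

Step 5
Reactants: 7 (R)-propargylic alcohol
Product: 8 (Z)-iodoalkene alcohol
Conditions: Red-Al, THF, 0 °C; then I2, −78 °C
Reagents that add atoms: iodine, II
Why: Alkoxide-directed trans-hydroalumination puts aluminium on the distal alkyne carbon (C4) cis to C2, and iodinolysis with retention should give the (Z)-iodoalkene that fixes the C3=C4 geometry.

Step 6
Reactants: 8 (Z)-iodoalkene alcohol
Product: 9 TIPS ether
Conditions: TIPSOTf, 2,6-lutidine, CH2Cl2, 0 °C
Reagents that add atoms: triisopropylsilyl triflate, CC(C)[Si](OS(=O)(=O)C(F)(F)F)(C(C)C)C(C)C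
Why: Silyl triflate protection of the hindered secondary allylic alcohol masks C2–OH until the last step.

Step 7
Reactants: 9 TIPS ether
Product: 10 C8 aldehyde
Conditions: (COCl)2, DMSO, CH2Cl2, −78 → −30 °C; Et3N
Reagents that add atoms: none
Why: Swern conditions oxidise a primary triethylsilyl ether directly to the aldehyde, while tertiary TBS, secondary TIPS and primary TBDPS ethers should be inert.

Step 8
Reactants: 11 3-(PMB-oxy)propanal; 12 tert-butyl acrylate
Product: 13 Morita–Baylis–Hillman alcohol (racemic)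
Conditions: DABCO, dioxane–H2O, rt
Reagents that add atoms: none
Why: The Morita–Baylis–Hillman reaction joins C7 to C11; the carbinol stereocentre is lost again in step 10.

Step 9
Reactants: 13 Morita–Baylis–Hillman alcohol
Product: 14 allylic acetate
Conditions: Ac2O, Et3N, DMAP (cat.), CH2Cl2, 0 °C
Reagents that add atoms: acetic anhydride, CC(=O)OC(C)=O
Why: Acetylation turns the hydroxyl into the leaving group needed for allylic borylation.

Step 10
Reactants: 14 allylic acetate
Product: 15 (E)-allylboronate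
Conditions: B2pin2, CuCl (cat.), LiCl, KOAc, DMF, rt
Reagents that add atoms: bis(pinacolato)diboron, CC1(C)OB(B2OC(C)(C)C(C)(C)O2)OC1(C)C
Why: Copper-catalysed SN2′ borylation of a Baylis–Hillman acetate should give the trisubstituted allylboronate with the ester trans to the C6 chain (CH2B cis to it).

Step 11
Reactants: 10 C8 aldehyde; 15 (E)-allylboronate
Product: 16 syn hydroxy ester (7R,8R)
Conditions: (S)-TRIP (10 mol %), 4 Å MS, toluene, 0 °C → rt; aqueous work-up
Reagents that add atoms: none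
Why: Chiral-phosphoric-acid-catalysed allylboration through a closed chair transition state should turn the CH2B-cis geometry into the C7/C8 syn diad, the catalyst (antipode chosen for the 8R sense) selecting the aldehyde face because the remote C10 and C2 centres exert little bias.

Step 12
Reactants: 17 crotonaldehyde
Product: 18 (Z)-2-iodobut-2-enal
Conditions: I2, K2CO3, DMAP (cat.), THF–H2O, rt
Reagents that add atoms: iodine, II
Why: Amine-catalysed α-iodination of an enal (addition, iodination, elimination) should give the Z isomer with iodine cis to the methyl group.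

Step 13
Reactants: 18 (Z)-2-iodobut-2-enal
Product: 19 (Z)-2-iodobut-2-en-1-ol
Conditions: NaBH4, CeCl3·7H2O, MeOH, 0 °C
Reagents that add atoms: none
Why: Luche 1,2-reduction of the enal leaves the iodoalkene geometry intact.

Step 14
Reactants: 19 (Z)-2-iodobut-2-en-1-ol
Product: 20 TBDPS ether
Conditions: TBDPSCl, imidazole, DMF, rt
Reagents that add atoms: tert-butyl(chloro)diphenylsilane, CC(C)(C)[Si](Cl)(c1ccccc1)c1ccccc1
Why: Standard silylation gives an acid-stable, non-leaving protecting group for the side-chain oxygen.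

Step 15
Reactants: 20 TBDPS ether
Product: 21 (Z)-silyloxymethyl crotonic acid
Conditions: t-BuLi (2.1 equiv), Et2O, −78 °C; CO2; cold dil. HCl
Reagents that add atoms: carbon dioxide, O=C=O
Why: Iodine–lithium exchange and carboxylation proceed with retention, so the carboxyl ends cis to the methyl group as in the target side chain.

Step 16
Reactants: 16 syn hydroxy ester; 21 (Z)-silyloxymethyl crotonic acid
Product: 22 C8 ester
Conditions: 21, 2,4,6-trichlorobenzoyl chloride, Et3N, THF; then 16, DMAP, toluene, 40 °C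
Reagents that add atoms: none
Why: Yamaguchi mixed-anhydride esterification is the usual way to acylate hindered carbinols with angelate-type acids without Z-to-E isomerisation.

Step 17
Reactants: 22 C8 ester
Product: 23 C5 primary alcohol
Conditions: DDQ, CH2Cl2–pH 7 buffer, 0 °C
Reagents that add atoms: none
Why: Oxidative cleavage of the PMB ether should leave all silyl ethers, both esters and the iodoalkene untouched.

Step 18
Reactants: 23 C5 primary alcohol
Product: 24 C5 aldehyde
Conditions: Dess–Martin periodinane, NaHCO3, CH2Cl2, rt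
Reagents that add atoms: none
Why: Buffered Dess–Martin oxidation gives the aldehyde without epimerising C7, which is β to it.

Step 19
Reactants: 24 C5 aldehyde
Product: 25 ten-membered allylic alcohol (C5 epimers)
Conditions: CrCl2 (10 equiv), NiCl2 (5 mol %), DMSO–THF, 0.002 M, rt
Reagents that add atoms: none
Why: Intramolecular Nozaki–Hiyama–Kishi coupling forms C4–C5 and the carbocycle with retention of the Z geometry, and the C5 configuration is irrelevant because both epimers converge in step 20.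

Step 20
Reactants: 25 ten-membered allylic alcohol
Product: 26 macrocyclic enone
Conditions: Dess–Martin periodinane, NaHCO3, CH2Cl2, rt
Reagents that add atoms: none
Why: Dess–Martin oxidation of the allylic alcohol installs the C5 ketone that activates C6 for the key step.

Step 21
Reactants: 26 macrocyclic enone
Product: 28 5-oxo acid, via trimethylsilyl ester 27 (not isolated)
Conditions: TMSOTf, 2,6-lutidine, CH2Cl2, 0 °C; then aq. citric acid–THF
Reagents that add atoms: trimethylsilyl triflate, C[Si](C)(C)OS(=O)(=O)C(F)(F)F (silyl group of 27 only)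
Why: Silyl-triflate-mediated cleavage of the tert-butyl ester (loss of isobutene, hydrolysis of the silyl ester) frees the acid under buffered conditions that spare the silyl ethers.

Step 22
Reactants: 28 5-oxo acid
Product: 30 trans-fused 5-oxo-6,12-lactone (6S), via C6 phenyl(tosyloxy)iodanyl ketone 29 (not isolated)
Conditions: PhI(OH)OTs (1.3 equiv), CH2Cl2, 25–40 °C
Reagents that add atoms: [hydroxy(tosyloxy)iodo]benzene, Cc1ccc(S(=O)(=O)O[I](O)c2ccccc2)cc1 (iodanyl group of 29 only)
Why: The acid exchanges onto iodine(III) and the C5 ketone, which can enolise only toward C6 because C4 is sp2, attacks the iodane to give the C6 iodanyl ketone 29; the carboxyl oxygen then displaces iodobenzene in an intramolecular SN2 reaction and so forms the O–C6 bond. The closest known reaction is the hypervalent-iodine (Koser reagent) oxidative lactonisation of 5-oxo carboxylic acids to 5-oxo-4-olides. The γ-lactone (O, C12, C11, C7, C6) closes in the 5-exo-tet mode. The new C6 stereocentre is controlled by C7: the C6 epimers of 29 interconvert through the enol, the one that cyclises with the C5 acyl group and C8 trans on the forming ring (H6/H7 anti) should react faster, and because C6–H remains α to the ketone a minor cis isomer can be equilibrated to it. The step needs α′-selectivity over γ-enolisation at C2 and over capture by tosylate or the alkenes; the sp2 C4, the bulky OTIPS at C2, the 1,4 placement of the carboxyl to C6 and the electron-poor character of all three alkenes should secure this.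

Step 23
Reactants: 30 trans-fused 5-oxo-6,12-lactone
Product: 31 5-hydroxy lactone (5S)
Conditions: NaBH4, CeCl3·7H2O, MeOH–THF, −78 °C
Reagents that add atoms: none
Why: Luche 1,2-reduction with hydride approaching anti to the C6–O bond (Felkin–Anh polar model) should give the 5,6-syn alcohol, cerium suppressing conjugate reduction of the α-methylene lactone.

Step 24
Reactants: 31 5-hydroxy lactone
Product: 32 triol
Conditions: TBAF, AcOH (1:1), THF, 0 °C → rt
Reagents that add atoms: none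
Why: Buffered fluoride should remove the two primary TBDPS ethers much faster than the secondary TIPS and tertiary TBS ethers, and the buffer prevents acyl migration.

Step 25
Reactants: 32 triol
Product: 33 triacetate
Conditions: Ac2O, pyridine, DMAP (cat.), CH2Cl2, 0 °C
Reagents that add atoms: acetic anhydride, CC(=O)OC(C)=O
Why: Acetylation of the two primary alcohols and the C5 secondary alcohol installs all three acetates while C2–O and C10–O remain silylated.

Step 26
Reactants: 33 triacetate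
Product: 34 target CNP0126757.1
Conditions: 48% aq. HF, MeCN, 0 °C → rt
Reagents that add atoms: none
Why: Acidic fluoride desilylation should remove the secondary TIPS and tertiary TBS ethers without affecting acetates, the crotonate ester or the α-methylene lactone.

**Compound list**

1 | (R)-mevalonolactone | O=C1C[C@](C)(O)CCO1 | starting material
2 | (R)-3,5-dihydroxy-N-methoxy-N,3-dimethylpentanamide | CON(C)C(=O)C[C@](C)(O)CCO | intermediate
3 | (R)-3-hydroxy-N-methoxy-N,3-dimethyl-5-(triethylsilyloxy)pentanamide | CON(C)C(=O)C[C@](C)(O)CCO[Si](CC)(CC)CC | intermediate (not isolated)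
4 | (R)-3-(tert-butyldimethylsilyloxy)-N-methoxy-N,3-dimethyl-5-(triethylsilyloxy)pentanamide | CON(C)C(=O)C[C@](C)(O[Si](C)(C)C(C)(C)C)CCO[Si](CC)(CC)CC | intermediate
5 | tert-butyl(diphenyl)(prop-2-yn-1-yloxy)silane | C#CCO[Si](c1ccccc1)(c1ccccc1)C(C)(C)C | starting material
6 | (R)-6-(TBS-oxy)-1-(TBDPS-oxy)-6-methyl-8-(TES-oxy)oct-2-yn-4-one | CC(C)(C)[Si](OCC#CC(=O)C[C@](C)(O[Si](C)(C)C(C)(C)C)CCO[Si](CC)(CC)CC)(c1ccccc1)c1ccccc1 | intermediate
7 | (4R,6R)-6-(TBS-oxy)-1-(TBDPS-oxy)-6-methyl-8-(TES-oxy)oct-2-yn-4-ol | CC(C)(C)[Si](OCC#C[C@H](O)C[C@](C)(O[Si](C)(C)C(C)(C)C)CCO[Si](CC)(CC)CC)(c1ccccc1)c1ccccc1 | intermediate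
8 | (2Z,4R,6R)-6-(TBS-oxy)-1-(TBDPS-oxy)-2-iodo-6-methyl-8-(TES-oxy)oct-2-en-4-ol | CC(C)(C)[Si](OC/C(I)=C/[C@H](O)C[C@](C)(O[Si](C)(C)C(C)(C)C)CCO[Si](CC)(CC)CC)(c1ccccc1)c1ccccc1 | intermediate
9 | 4-O-triisopropylsilyl ether of 8 | CC(C)(C)[Si](OC/C(I)=C/[C@H](O[Si](C(C)C)(C(C)C)C(C)C)C[C@](C)(O[Si](C)(C)C(C)(C)C)CCO[Si](CC)(CC)CC)(c1ccccc1)c1ccccc1 | intermediate
10 | (3S,5R,6Z)-3-(TBS-oxy)-8-(TBDPS-oxy)-7-iodo-3-methyl-5-(TIPS-oxy)oct-6-enal | CC(C)(C)[Si](OC/C(I)=C/[C@H](O[Si](C(C)C)(C(C)C)C(C)C)C[C@](C)(O[Si](C)(C)C(C)(C)C)CC=O)(c1ccccc1)c1ccccc1 | intermediate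
11 | 3-[(4-methoxybenzyl)oxy]propanal | COc1ccc(COCCC=O)cc1 | starting material
12 | tert-butyl acrylate | C=CC(=O)OC(C)(C)C | starting material
13 | tert-butyl 3-hydroxy-5-[(4-methoxybenzyl)oxy]-2-methylenepentanoate (racemic) | C=C(C(=O)OC(C)(C)C)C(O)CCOCc1ccc(OC)cc1 | intermediate
14 | tert-butyl 3-acetoxy-5-[(4-methoxybenzyl)oxy]-2-methylenepentanoate (racemic) | C=C(C(=O)OC(C)(C)C)C(OC(C)=O)CCOCc1ccc(OC)cc1 | intermediate
15 | tert-butyl (E)-5-[(4-methoxybenzyl)oxy]-2-[(4,4,5,5-tetramethyl-1,3,2-dioxaborolan-2-yl)methyl]pent-2-enoate | CC(C)(C)OC(=O)/C(CB1OC(C)(C)C(C)(C)O1)=C/CCOCc1ccc(OC)cc1 | intermediate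
16 | tert-butyl (7R,8R)-8-hydroxy-4-iodo-5-(PMB-oxy)-10-(TBS-oxy)-15-(TBDPS-oxy)-2-(TIPS-oxy)-4,5-secogermacra-3Z,11(13)-dien-12-oate (C2, C10 as in 10) | CC(C)(C)[Si](OC/C(I)=C/[C@H](O[Si](C(C)C)(C(C)C)C(C)C)C[C@](C)(O[Si](C)(C)C(C)(C)C)C[C@@H](O)[C@H](CCOCc1ccc(OC)cc1)C(=C)C(=O)OC(C)(C)C)(c1ccccc1)c1ccccc1 | intermediate
17 | (E)-but-2-enal (crotonaldehyde) | C/C=C/C=O | starting material
18 | (Z)-2-iodobut-2-enal | C/C=C(\I)C=O | intermediate
19 | (Z)-2-iodobut-2-en-1-ol | C/C=C(\I)CO | intermediate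
20 | (Z)-tert-butyl[(2-iodobut-2-en-1-yl)oxy]diphenylsilane | C/C=C(\I)CO[Si](c1ccccc1)(c1ccccc1)C(C)(C)C | intermediate
21 | (Z)-2-{[(tert-butyldiphenylsilyl)oxy]methyl}but-2-enoic acid | C/C=C(\C(=O)O)CO[Si](c1ccccc1)(c1ccccc1)C(C)(C)C | intermediate
22 | 8-O-[(Z)-2-(TBDPS-oxymethyl)but-2-enoyl] ester of 16 | CC(C)(C)[Si](OC/C(I)=C/[C@H](O[Si](C(C)C)(C(C)C)C(C)C)C[C@](C)(O[Si](C)(C)C(C)(C)C)C[C@@H](OC(=O)/C(=C\C)CO[Si](c1ccccc1)(c1ccccc1)C(C)(C)C)[C@H](CCOCc1ccc(OC)cc1)C(=C)C(=O)OC(C)(C)C)(c1ccccc1)c1ccccc1 | intermediate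
23 | C5 primary alcohol (PMB removed from 22) | CC(C)(C)[Si](OC/C(I)=C/[C@H](O[Si](C(C)C)(C(C)C)C(C)C)C[C@](C)(O[Si](C)(C)C(C)(C)C)C[C@@H](OC(=O)/C(=C\C)CO[Si](c1ccccc1)(c1ccccc1)C(C)(C)C)[C@H](CCO)C(=C)C(=O)OC(C)(C)C)(c1ccccc1)c1ccccc1 | intermediate
24 | C5 aldehyde | CC(C)(C)[Si](OC/C(I)=C/[C@H](O[Si](C(C)C)(C(C)C)C(C)C)C[C@](C)(O[Si](C)(C)C(C)(C)C)C[C@@H](OC(=O)/C(=C\C)CO[Si](c1ccccc1)(c1ccccc1)C(C)(C)C)[C@H](CC=O)C(=C)C(=O)OC(C)(C)C)(c1ccccc1)c1ccccc1 | intermediate
25 | tert-butyl 5-hydroxy-8-acyloxy-10-(TBS-oxy)-15-(TBDPS-oxy)-2-(TIPS-oxy)germacra-3Z,11(13)-dien-12-oate (C5 epimers; other centres as in 22) | C=C(C(=O)OC(C)(C)C)[C@H]1CC(O)/C(CO[Si](c2ccccc2)(c2ccccc2)C(C)(C)C)=C\[C@H](O[Si](C(C)C)(C(C)C)C(C)C)C[C@](C)(O[Si](C)(C)C(C)(C)C)C[C@H]1OC(=O)/C(=C\C)CO[Si](c1ccccc1)(c1ccccc1)C(C)(C)C | intermediate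
26 | 5-oxo analogue of 25 (macrocyclic Z-enone) | C=C(C(=O)OC(C)(C)C)[C@H]1CC(=O)/C(CO[Si](c2ccccc2)(c2ccccc2)C(C)(C)C)=C\[C@H](O[Si](C(C)C)(C(C)C)C(C)C)C[C@](C)(O[Si](C)(C)C(C)(C)C)C[C@H]1OC(=O)/C(=C\C)CO[Si](c1ccccc1)(c1ccccc1)C(C)(C)C | intermediate
27 | trimethylsilyl ester corresponding to 26 | C=C(C(=O)O[Si](C)(C)C)[C@H]1CC(=O)/C(CO[Si](c2ccccc2)(c2ccccc2)C(C)(C)C)=C\[C@H](O[Si](C(C)C)(C(C)C)C(C)C)C[C@](C)(O[Si](C)(C)C(C)(C)C)C[C@H]1OC(=O)/C(=C\C)CO[Si](c1ccccc1)(c1ccccc1)C(C)(C)C | intermediate (not isolated)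
28 | 5-oxo-germacra-3Z,11(13)-dien-12-oic acid (protected as in 26) | C=C(C(=O)O)[C@H]1CC(=O)/C(CO[Si](c2ccccc2)(c2ccccc2)C(C)(C)C)=C\[C@H](O[Si](C(C)C)(C(C)C)C(C)C)C[C@](C)(O[Si](C)(C)C(C)(C)C)C[C@H]1OC(=O)/C(=C\C)CO[Si](c1ccccc1)(c1ccccc1)C(C)(C)C | intermediate
29 | 6-[phenyl(tosyloxy)-λ3-iodanyl] derivative of 28 (C6 epimers) | C=C(C(=O)O)[C@H]1C([I](c2ccccc2)OS(=O)(=O)c2ccc(C)cc2)C(=O)/C(CO[Si](c2ccccc2)(c2ccccc2)C(C)(C)C)=C\[C@H](O[Si](C(C)C)(C(C)C)C(C)C)C[C@](C)(O[Si](C)(C)C(C)(C)C)C[C@H]1OC(=O)/C(=C\C)CO[Si](c1ccccc1)(c1ccccc1)C(C)(C)C | intermediate (not isolated)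
30 | (6S,7R,8R)-5-oxo-6,12-olide, trans-fused α-methylene lactone (silyl groups as in 28) | C=C1C(=O)O[C@H]2[C@H]1[C@H](OC(=O)/C(=C\C)CO[Si](c3ccccc3)(c3ccccc3)C(C)(C)C)C[C@@](C)(O[Si](C)(C)C(C)(C)C)C[C@@H](O[Si](C(C)C)(C(C)C)C(C)C)/C=C(/CO[Si](c3ccccc3)(c3ccccc3)C(C)(C)C)C2=O | intermediate
31 | (5S)-5-hydroxy lactone | C=C1C(=O)O[C@H]2[C@H]1[C@H](OC(=O)/C(=C\C)CO[Si](c3ccccc3)(c3ccccc3)C(C)(C)C)C[C@@](C)(O[Si](C)(C)C(C)(C)C)C[C@@H](O[Si](C(C)C)(C(C)C)C(C)C)/C=C(/CO[Si](c3ccccc3)(c3ccccc3)C(C)(C)C)[C@@H]2O | intermediate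
32 | triol (5-OH, 15-OH, side-chain CH2OH free; 2-O-TIPS, 10-O-TBS) | C=C1C(=O)O[C@H]2[C@H]1[C@H](OC(=O)/C(=C\C)CO)C[C@@](C)(O[Si](C)(C)C(C)(C)C)C[C@@H](O[Si](C(C)C)(C(C)C)C(C)C)/C=C(/CO)[C@@H]2O | intermediate
33 | 2-O-TIPS, 10-O-TBS ether of the target (triacetate) | C=C1C(=O)O[C@H]2[C@H]1[C@H](OC(=O)/C(=C\C)COC(C)=O)C[C@@](C)(O[Si](C)(C)C(C)(C)C)C[C@@H](O[Si](C(C)C)(C(C)C)C(C)C)/C=C(/COC(C)=O)[C@@H]2OC(C)=O | intermediate
34 | CNP0126757.1 (2R,5S,6S,7R,8R,10S) | C=C1C(=O)O[C@H]2[C@H]1[C@H](OC(=O)/C(=C\C)COC(C)=O)C[C@@](C)(O)C[C@@H](O)/C=C(/COC(C)=O)[C@@H]2OC(C)=O | target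

**Count and risks**

Total step count: 26. Longest linear sequence: 19 (steps 1–7, 11, 16–26).

Steps most likely to fail:

Step 22 (oxidative lactonisation). The iodane may be captured by tosylate, enolisation may occur toward C2, or face selection at C6 may be poor. Fallback by the classical two-stage route, setting out from 28: α′-bromination with phenyltrimethylammonium tribromide (THF, 0 °C) should give the 6-bromo-5-oxo acid F1. Treatment with Cs2CO3 in DMF then lets the carboxylate displace bromide at the α-keto carbon; the bromide epimerises through the enol, so the trans-lactone should form preferentially. The route is rejoined at 30.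

Step 19 (Nozaki–Hiyama–Kishi macrocyclisation). Ring closure may lose out to oligomerisation, or the hindered vinylchromium may eliminate the allylic silyloxy group. Fallback by acyl coupling instead of aldehyde addition, setting out from 23: oxidation (TEMPO, PhI(OAc)2, MeCN–H2O) gives the 5-carboxylic acid F2, and 2,2′-dipyridyl disulfide/PPh3 converts it to the S-(pyridin-2-yl) thioester F3. Nickel-catalysed reductive macro-ketonisation of the vinyl iodide with the thioester (NiBr2·dtbbpy, Cp2ZrCl2, Zn, DMI, high dilution; one-pot Ni/Zr ketone synthesis type) should give enone 26 directly, so steps 18–20 are bypassed.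

Step 11 (allylboration). The electron-poor boronate may react sluggishly under chiral-acid catalysis, or catalyst control over the aldehyde face may be insufficient. Fallback by reagent control, setting out from 14: copper-catalysed borylation with bis(diisopropyl L-tartrato)diboron gives the tartrate allylboronate F4. It adds without catalyst to aldehyde 10 (toluene, 4 Å MS, −78 °C → rt; Roush-type tartrate allylboration through the same chair transition state) and rejoins the route at 16. The tartrate antipode is used if the sense of induction proves opposite.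

Further compounds
F1 | step 22 | 6-bromo-5-oxo acid (C6 epimers; otherwise as 28) | C=C(C(=O)O)[C@H]1C(Br)C(=O)/C(CO[Si](c2ccccc2)(c2ccccc2)C(C)(C)C)=C\[C@H](O[Si](C(C)C)(C(C)C)C(C)C)C[C@](C)(O[Si](C)(C)C(C)(C)C)C[C@H]1OC(=O)/C(=C\C)CO[Si](c1ccccc1)(c1ccccc1)C(C)(C)C
F2 | step 19 | 5-carboxylic acid from 23 (4,5-seco series) | CC(C)(C)[Si](OC/C(I)=C/[C@H](O[Si](C(C)C)(C(C)C)C(C)C)C[C@](C)(O[Si](C)(C)C(C)(C)C)C[C@@H](OC(=O)/C(=C\C)CO[Si](c1ccccc1)(c1ccccc1)C(C)(C)C)[C@H](CC(=O)O)C(=C)C(=O)OC(C)(C)C)(c1ccccc1)c1ccccc1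
F3 | step 19 | S-(pyridin-2-yl) thioester of F2 | CC(C)(C)[Si](OC/C(I)=C/[C@H](O[Si](C(C)C)(C(C)C)C(C)C)C[C@](C)(O[Si](C)(C)C(C)(C)C)C[C@@H](OC(=O)/C(=C\C)CO[Si](c1ccccc1)(c1ccccc1)C(C)(C)C)[C@H](CC(=O)Sc1ccccn1)C(=C)C(=O)OC(C)(C)C)(c1ccccc1)c1ccccc1
F4 | step 11 | tert-butyl (E)-2-{[(4R,5R)-4,5-bis(isopropoxycarbonyl)-1,3,2-dioxaborolan-2-yl]methyl}-5-[(4-methoxybenzyl)oxy]pent-2-enoate | CC(C)OC(=O)[C@@H]1OB(C/C(=C\CCOCc2ccc(OC)cc2)C(=O)OC(C)(C)C)O[C@H]1C(=O)OC(C)C
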